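## Retrosynthetic overview
1. The C2' prenyl group is relayed from O3' by an aromatic Claisen [3,3] shift of the 3'-O-(1,1-dimethylallyl) ether of 5,7,3',4'-tetrahydroxyisoflavone. C4' is blocked by OH, so only C2' can accept it.
2. Key disconnection: the aryl C3'–O bond. It leads back to a ring B o-quinone diazide (carbene carbon at C3', O4' already in place) and 2-methylbut-3-en-2-ol, joined by O–H insertion.
3. The diazide comes from the 3'-amine, and the amine from 5,7,4'-trihydroxy-3'-nitroisoflavone.
4. Ring C comes from O1–C2 closure of a deoxybenzoin with one carbon from DMF. The deoxybenzoin comes from phloroglucinol and 4-hydroxy-3-nitrophenylacetic acid.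
5. Ring order: rings A and B are bought, ring C is closed in step 1, and no ring is formed later. No protecting groups are used.

Assumption: the target has no stereocentre and no stereogenic double bond (the prenyl C=C carries two methyl groups). It is achiral, the given SMILES defines it fully, and no configuration has to be set.

## Route

Step 1
Reactants: 1 phloroglucinol (benzene-1,3,5-triol); 2 4-hydroxy-3-nitrophenylacetic acid
Product: 4 5,7,4'-trihydroxy-3'-nitroisoflavone (3'-nitrogenistein), via deoxybenzoin 3 (not isolated)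
Conditions: BF3·OEt2 (solvent), 85 °C, 2 h; then DMF, MsCl (3 equiv), 50 to 75 °C, 3 h; H2O quench
Reagents that add atoms: N,N-dimethylformamide, CN(C)C=O
Why: Friedel–Crafts C-acylation of the symmetric, very nucleophilic phloroglucinol gives the deoxybenzoin, its activated CH2 is formylated by the Vilsmeier-type reagent from DMF and MsCl, and the ortho phenol closes ring C by addition–elimination at the enaminone carbon (O1–C2 bond), while the nitro group and free phenols are inert and no stereocentre is formed.

Step 2
Reactants: 4 5,7,4'-trihydroxy-3'-nitroisoflavone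
Product: 5 3'-amino-5,7,4'-trihydroxyisoflavone
Conditions: H2 (1 atm), 10% Pd/C, MeOH–THF, rt, 1 h, stopped at 3 equiv H2; filtered under N2 and used at once
Reagents that add atoms: none
Why: Catalytic hydrogenation of an aromatic nitro group is much faster than saturation of the chromone C2=C3 bond at 1 atm and room temperature, so the o-aminophenol forms cleanly.

Step 3
Reactants: 5 3'-amino-5,7,4'-trihydroxyisoflavone
Product: 6 3-(3-diazo-4-oxocyclohexa-1,5-dien-1-yl)-5,7-dihydroxy-4H-chromen-4-one (ring B o-quinone diazide)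
Conditions: t-BuONO (1.05 equiv), AcOH (10 mol %), THF–MeOH, 0 °C, dark, 30 min; concentrated below 20 °C, used crude
Reagents that add atoms: tert-butyl nitrite, CC(C)(C)ON=O
Why: In this alkyl nitrite diazotisation of an o-aminophenol, N-nitrosation outruns C-nitrosation of the acyl-deactivated ring A, and the o-hydroxydiazonium ion (pKa about 4) at once loses its proton to give the neutral diazide, which is too weak an electrophile for azo coupling.

Step 4
Reactants: 6 ring B o-quinone diazide; 7 2-methylbut-3-en-2-ol
Product: 9 5,7,3',4'-tetrahydroxy-2'-(3,3-dimethylallyl)isoflavone (target), via tert-prenyl ether 8 (not isolated)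
Conditions: Rh2(OAc)4 (2 mol %), 7 as solvent (0.02 M in 6, slow addition), 70 °C, dark, 2 h; then sealed tube, 115 °C, 8 h, N2
Reagents that add atoms: none
Why: Proposed new method: dirhodium tetraacetate (divalent rhodium) expels N2 from the diazide to give an electrophilic quinoid carbene fixed at C3', the oxygen of the tertiary allylic alcohol (about 500-fold excess over the ring A phenols, and with no carbinol C–H that could reduce the carbene) attacks it to give an oxonium ylide, and proton transfer to the adjacent O4' restores aromaticity, so the aryl C3'–O bond forms at only one of the two catechol oxygens without any protecting group; on heating in the protic medium, ether 8 undergoes the gem-dimethyl- and hydrogen-bond-accelerated aromatic Claisen [3,3] shift, which can end only at C2' because C4' carries OH, and this delivers the linear prenyl group; the closest known reaction types are rhodium-carbenoid O–H insertion of α-diazocarbonyl compounds and diazonaphthoquinones into simple alcohols and the Claisen rearrangement of 1,1-dimethylallyl aryl ethers, neither of which has been shown for a monocyclic o-quinone diazide of an unprotected polyphenol or with a tertiary allylic alcohol; no stereocentre is formed.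

## Compound list
1 | phloroglucinol | Oc1cc(O)cc(O)c1 | starting material
2 | 4-hydroxy-3-nitrophenylacetic acid | OC(=O)Cc1ccc(O)c([N+](=O)[O-])c1 | starting material
3 | 2-(4-hydroxy-3-nitrophenyl)-1-(2,4,6-trihydroxyphenyl)ethan-1-one (deoxybenzoin) | O=C(Cc1ccc(O)c([N+](=O)[O-])c1)c1c(O)cc(O)cc1O | intermediate
4 | 5,7,4'-trihydroxy-3'-nitroisoflavone | O=c1c(-c2ccc(O)c([N+](=O)[O-])c2)coc2cc(O)cc(O)c12 | intermediate
5 | 3'-amino-5,7,4'-trihydroxyisoflavone | O=c1c(-c2ccc(O)c(N)c2)coc2cc(O)cc(O)c12 | intermediate
6 | 3-(3-diazo-4-oxocyclohexa-1,5-dien-1-yl)-5,7-dihydroxy-4H-chromen-4-one | O=C1C=CC(c2coc3cc(O)cc(O)c3c2=O)=CC1=[N+]=[N-] | intermediate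
7 | 2-methylbut-3-en-2-ol | C=CC(C)(C)O | starting material
8 | 5,7,4'-trihydroxy-3'-(2-methylbut-3-en-2-yloxy)isoflavone | C=CC(C)(C)Oc1cc(-c2coc3cc(O)cc(O)c3c2=O)ccc1O | intermediate
9 | 5,7,3',4'-tetrahydroxy-2'-(3,3-dimethylallyl)isoflavone | CC(C)=CCc1c(-c2coc3cc(O)cc(O)c3c2=O)ccc(O)c1O | target

## Step count and risks
Total step count: 4. Longest linear sequence: 4 (1 to 4 to 5 to 6 to 9).

**Step 4 (proposed new step).**
- Risks before the ether forms: the carbene may add to the vinyl group (cyclopropane or dihydrobenzofuran), the ylide may undergo a [2,3] shift, or the diazide may ring-contract by Wolff rearrangement.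
- Risk after the ether forms: ether 8 may lose isoprene before it rearranges.
- The fallback uses known chemistry only. It sets out from 6 and comes back at 9.
- Acidifying 6 in the presence of iodide (KI, TsOH·H2O, MeCN–H2O, 0 °C to rt, iododediazoniation) gives 5,7,4'-trihydroxy-3'-iodoisoflavone F1.
- MOMCl and i-Pr2NEt in CH2Cl2 cap the two non-chelated phenols to give 5-hydroxy-3'-iodo-7,4'-bis(methoxymethoxy)isoflavone F2.
- Miyaura borylation (B2pin2, PdCl2(dppf), KOAc, dioxane, 90 °C) gives 5-hydroxy-7,4'-bis(methoxymethoxy)-3'-(4,4,5,5-tetramethyl-1,3,2-dioxaborolan-2-yl)isoflavone F3.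
- NaBO3·4H2O in THF–H2O at rt oxidises it to 5,3'-dihydroxy-7,4'-bis(methoxymethoxy)isoflavone F4, in which 3'-OH is the only reactive phenol.
- Separately, 7 is treated with n-BuLi and Boc2O in THF to give tert-butyl 2-methylbut-3-en-2-yl carbonate F5.
- Pd(PPh3)4 (zerovalent palladium, 3 mol %) in THF at 0 °C joins F4 and F5. This is the known decarboxylative, branched-selective O-allylation, and it gives 5-hydroxy-7,4'-bis(methoxymethoxy)-3'-(2-methylbut-3-en-2-yloxy)isoflavone F6.
- Thermal Claisen rearrangement in N,N-diethylaniline at 130 °C gives 5,3'-dihydroxy-7,4'-bis(methoxymethoxy)-2'-(3-methylbut-2-enyl)isoflavone F7.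
- 3 M HCl in MeOH at 50 °C removes both MOM groups to give 9.

**Step 3.**
- Risks: C-nitrosation or azo coupling at C6 or C8 of ring A, and loss of the light- and heat-sensitive neutral diazide on isolation.
- The fallback sets out from 5 and comes back at 6.
- The amine is diazotised in strong mineral acid (NaNO2, 48% aq HBF4, 0 °C). There the chromone carbonyl is protonated and ring A no longer acts as a nucleophile.
- 2-Hydroxy-5-(5,7-dihydroxy-4-oxo-4H-chromen-3-yl)benzenediazonium tetrafluoroborate F8 precipitates, is filtered off and serves as the storage form.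
- It is deprotonated with NaOAc (1 equiv) in 7 just before Rh2(OAc)4 is added, so 6 forms in the flask of step 4 and is never isolated.

**Step 1.**
- Risks: sluggish acylation with the nitro acid, or incomplete ring closure of boron-chelated material in the one-pot sequence.
- The fallback sets out from 1, passes through isolated 3 and comes back at 4.
- 4-Hydroxyphenylacetonitrile is nitrated (HNO3, AcOH, 10 °C) to 2-(4-hydroxy-3-nitrophenyl)acetonitrile F9.
- Houben–Hoesch reaction of 1 with F9 (HCl gas, ZnCl2, Et2O, 0 °C) precipitates 2-(4-hydroxy-3-nitrophenyl)-1-(2,4,6-trihydroxyphenyl)ethan-1-iminium chloride F10.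
- Boiling water hydrolyses it to 3.
- Ring C is then closed under mildly basic conditions with HC(OEt)3 and morpholine in DMF at 100 °C to give 4.

## Further compounds
F1 | step 4 | 5,7,4'-trihydroxy-3'-iodoisoflavone | O=c1c(-c2ccc(O)c(I)c2)coc2cc(O)cc(O)c12
F2 | step 4 | 5-hydroxy-3'-iodo-7,4'-bis(methoxymethoxy)isoflavone | O=c1c(-c2ccc(OCOC)c(I)c2)coc2cc(OCOC)cc(O)c12
F3 | step 4 | 5-hydroxy-7,4'-bis(methoxymethoxy)-3'-(4,4,5,5-tetramethyl-1,3,2-dioxaborolan-2-yl)isoflavone | O=c1c(-c2ccc(OCOC)c(B3OC(C)(C)C(C)(C)O3)c2)coc2cc(OCOC)cc(O)c12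
F4 | step 4 | 5,3'-dihydroxy-7,4'-bis(methoxymethoxy)isoflavone | O=c1c(-c2ccc(OCOC)c(O)c2)coc2cc(OCOC)cc(O)c12
F5 | step 4 | tert-butyl 2-methylbut-3-en-2-yl carbonate | C=CC(C)(C)OC(=O)OC(C)(C)C
F6 | step 4 | 5-hydroxy-7,4'-bis(methoxymethoxy)-3'-(2-methylbut-3-en-2-yloxy)isoflavone | C=CC(C)(C)Oc1cc(-c2coc3cc(OCOC)cc(O)c3c2=O)ccc1OCOC
F7 | step 4 | 5,3'-dihydroxy-7,4'-bis(methoxymethoxy)-2'-(3-methylbut-2-enyl)isoflavone | CC(C)=CCc1c(-c2coc3cc(OCOC)cc(O)c3c2=O)ccc(OCOC)c1O
F8 | step 3 | 2-hydroxy-5-(5,7-dihydroxy-4-oxo-4H-chromen-3-yl)benzenediazonium tetrafluoroborate | Oc1ccc(-c2coc3cc(O)cc(O)c3c2=O)cc1[N+]#N.F[B-](F)(F)F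
F9 | step 1 | 2-(4-hydroxy-3-nitrophenyl)acetonitrile | N#CCc1ccc(O)c([N+](=O)[O-])c1
F10 | step 1 | 2-(4-hydroxy-3-nitrophenyl)-1-(2,4,6-trihydroxyphenyl)ethan-1-iminium chloride | [NH2+]=C(Cc1ccc(O)c([N+](=O)[O-])c1)c1c(O)cc(O)cc1O.[Cl-]
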